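- The precatalyst is charged at 5.6 µM in each flask, and c(target) at 15 min is weighed here against one quantity, the capacity.

| setting | grey | teal | gamma | delta | beta | epsilon | theta |
|---|---|---|---|---|---|---|---|
| starting material | 0.0052 M | 0.023 M | 0.0012 M | 0.0025 M | 0.0050 M | 0.010 M | 0.020 M |
| precatalyst | 5.6 µM | 5.6 µM | 5.6 µM | 5.6 µM | 5.6 µM | 5.6 µM | 5.6 µM |
| remark | run made earlier | run made earlier |  |  |  |  |  |
| time |  |  | 15 min | 15 min | 15 min | 15 min | 15 min |

- grey (time / min: target / %, starting material / %): 1.00: 3.7, 98.5; 2.50: 6.7, 92.6; 5.00: 21.2, 80.3; 8.00: 36.9, 63.5
- teal (time / min: target / %, starting material / %): 0.667: 0, 100.7; 1.33: 0.2, 100.7; 3.00: 1.9, 99.5; 8.00: 7.7, 91.6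

(scatter of a reading: 1 percentage point)

- the earlier runs were read with a standard deviation of 1 percentage point
- "hardly changes" means that all values lie within two and a half points (for a concentration: within two and a half percent of the largest)

- [target] at the end for gamma, delta, beta, epsilon, theta, in this order
- the course of these numbers from the first flask to the last (hardly changes / rises, then falls / rises all the way / falls all the way / falls, then rises)

- Between 5.00 min and 8.00 min, grey gains 2.72 × 10⁻⁴ M/min of target. Between 3.00 min and 8.00 min, teal gains 2.67 × 10⁻⁴ M/min, although its charge is 4.42 times grey's. These nearly equal slopes read as zero order in starting material.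
- The capacity, meaning the c(target) reached at 15 min when a run's last reading is carried on at its own late slope, is 0.00382 M from grey. From teal it is 0.00364 M, a reading from a different run.
- Against the charge, this reckoning starts on the line c(target) = charge, with slope one and the starting material as limiting reagent, so gamma and delta sit at 0.0012 M and 0.0025 M.
- The knee lies where the charge equals the capacity, between delta and beta. Beyond it the row runs into a level near 0.00382 M for beta and epsilon, sinking toward 0.00364 M at teal's charge.
- The line is the weak stretch, since grey's last reading stands at c(starting material) = 0.00330 M, and gamma and delta are charged lower than that.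
- The forecast prints 0.0012 M, 0.0025 M, 0.0038 M, 0.0037 M and 0.0035 M, with the shape "rises, then falls". It says “The two dilute flasks should therefore finish, or nearly finish”. For epsilon it stands slightly lower than this reckoning.
- The flasks give 8.67 × 10⁻⁴ M, 0.00173 M, 0.00304 M, 0.00400 M and 0.00317 M, with the shape "rises, then falls".

    starting material + enzyme → target + enzyme, rate k1*[starting material]*[enzyme]/(1 + ([starting material]/Km1) + ([starting material]/Ksi1)^2) (11.6 mM, 7.92 mM, k = 1.61 × 10⁵ /M/min)
    precatalyst → enzyme (k = 0.0667 /min)
    2 starting material → self-condensation product (k = 0.0375 /M/min)
    enzyme → spent catalyst (k = 0.363 /min)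

- Epsilon lands at 105% of the capacity, but theta reaches 83.0%. In theta, the conversion of enzyme into spent catalyst and the crowding by c(starting material) in the rate law act together, each a part of the reason: theta gives 0.0131 M without the first and 0.00892 M without the second. The capacity exceeds gamma's charge, yet at 15.0 min gamma holds 72.2% of its charge as target, and without the conversion of enzyme into spent catalyst gamma gives 0.00119 M from its charge of 0.0012 M.

(The earlier runs and the new flask are calculated on assumed constants, noise included.)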